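**Retrosynthetic overview**
- 18 ⇒ 17: the 3-OH is unmasked last (SEM ether), so that no enolic OH is present while a ketene is in the flask.
- 17 ⇒ 13: ring A is cut at C4a–C5. C5, C6 and C7 come from an acylketene (from an acyl Meldrum's acid) whose enol is the dienylketene C5=C6–C7=C8–C8a=C4a, which closes by 6π-electrocyclisation.
- 13 ⇒ acid 11 + Meldrum's acid 12; 11 ⇒ 8 by carboxylation of the CH2OMe carbon (C8); 8 ⇒ bromide 7 + boronic acid 3 (ring B attached at C2 by Suzuki coupling).
- The route rests on one feature: ring C (O1, C2, C3, C4, C4a, C8a) with its 3-OH, together with the oxygen-bearing carbon C8 on C8a, is the 3-hydroxy-4-pyranone skeleton of kojic acid 4. Only C7, C6 and C5 have to be added.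
- Ring order: ring C is bought (kojic acid), ring B is attached, ring A is formed last.

Key step: step 8

Remark: atoms are numbered as in the flavone (flavone C2, C3, C4, C4a, C8a and C8 are kojic acid C6, C5, C4, C3, C2 and its CH2 carbon). SEM = 2-(trimethylsilyl)ethoxymethyl, prenyl = 3-methylbut-2-enyl. The target has no stereocentre; the single centres of 10, 11, 13, 14 and 16 are racemic and are erased in step 8.

**Step 1**
Reactants: 1 4-hydroxyphenylboronic acid; 2 prenyl bromide
Product: 3 4-(prenyloxy)phenylboronic acid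
Conditions: K2CO3, DMF, rt
Reagents that add atoms: none
Why: Williamson ether synthesis, in which the carbonate-generated phenoxide displaces the primary allylic bromide by SN2 while the boronic acid group is left untouched.

**Step 2**
Reactants: 4 kojic acid
Product: 5 2-bromo-3-hydroxy-6-(hydroxymethyl)-4H-pyran-4-one (6-bromokojic acid)
Conditions: NBS (1.0 equiv), DMF, 0 °C → rt, dark
Reagents that add atoms: N-bromosuccinimide, O=C1CCC(=O)N1Br
Why: Electrophilic halogenation of an enol, since kojic C6 is the position ortho to the enolic OH at which kojic acid takes up electrophiles, whereas C3 has no such activation.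

**Step 3**
Reactants: 5 6-bromokojic acid
Product: 6 2-bromo-6-(hydroxymethyl)-3-(SEM-oxy)-4H-pyran-4-one
Conditions: SEMCl (1.05 equiv), K2CO3, DMF, 0 °C → rt
Reagents that add atoms: 2-(trimethylsilyl)ethoxymethyl chloride, C[Si](C)(C)CCOCCl
Why: Williamson-type O-alkylation of the potassium enolate of the acidic 3-hydroxy-4-pyranone by the hard chloromethyl ether, with carbonate too weak to deprotonate the primary alcohol, which should stay free.

**Step 4**
Reactants: 6 2-bromo-6-(hydroxymethyl)-3-(SEM-oxy)-4H-pyran-4-one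
Product: 7 2-bromo-6-(methoxymethyl)-3-(SEM-oxy)-4H-pyran-4-one
Conditions: MeI (excess), Ag2O, MeCN, 4 Å MS, rt → 40 °C, dark
Reagents that add atoms: iodomethane, CI
Why: Purdie methylation (silver-assisted SN2 of the neutral alcohol on MeI), which forms the methyl ether without an alkoxide that could displace the vinylogous acyl bromide or open the pyranone.

**Step 5**
Reactants: 7 2-bromo-6-(methoxymethyl)-3-(SEM-oxy)-4H-pyran-4-one; 3 4-(prenyloxy)phenylboronic acid
Product: 8 6-(methoxymethyl)-2-[4-(prenyloxy)phenyl]-3-(SEM-oxy)-4H-pyran-4-one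
Conditions: Pd(dppf)Cl2 (cat.), K3PO4, dioxane/H2O (10:1), 80 °C
Reagents that add atoms: none
Why: Suzuki–Miyaura coupling, in which the C–Br bond of the vinylogous acyl bromide adds readily to zerovalent palladium, while phosphate with little water keeps hydrolysis of the bromide and ionisation of the hindered prenyl ether slow.

**Step 6**
Reactants: 8 6-(methoxymethyl)-2-[4-(prenyloxy)phenyl]-3-(SEM-oxy)-4H-pyran-4-one
Product: 11 (RS)-2-methoxy-2-{4-oxo-6-[4-(prenyloxy)phenyl]-5-(SEM-oxy)-4H-pyran-2-yl}acetic acid, via lithium dienolate 9 (not isolated), via lithium carboxylate 10 (not isolated)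
Conditions: LiN(SiMe3)2 (1.05 equiv), THF, −78 °C; CO2 (g), −78 → −30 °C; 1 M HCl to pH 3, 0 °C; crude acid kept cold and used at once
Reagents that add atoms: carbon dioxide, O=C=O
Why: Lateral (vinylogous) deprotonation of a 2-alkyl-4-pyranone gives the extended enolate 9, which should be carboxylated at the exocyclic carbon so that the pyranone is restored; the new centre at C8 forms racemic and is erased in step 8.

**Step 7**
Reactants: 11 the α-methoxy acid; 12 Meldrum's acid
Product: 13 (RS)-5-(1-hydroxy-2-methoxy-2-{4-oxo-6-[4-(prenyloxy)phenyl]-5-(SEM-oxy)-4H-pyran-2-yl}ethylidene)-2,2-dimethyl-1,3-dioxane-4,6-dione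
Conditions: DCC, DMAP, CH2Cl2, −10 °C → rt; cold aq. KHSO4 wash; used crude
Reagents that add atoms: none
Why: Steglich-type carbodiimide/DMAP C-acylation of Meldrum's acid, the standard entry to acyl Meldrum's acids, run cold because the activated acid has an acidic α-hydrogen.

**Step 8**
Reactants: 13 the acyl Meldrum's acid
Product: 17 5,7-dihydroxy-8-methoxy-4'-prenyloxy-3-(SEM-oxy)flavone, via acylketene 14 (not isolated), via dienylketene 15 (not isolated), via cyclohexadienone 16 (not isolated)
Conditions: PhMe, 110 °C, Ar, slow addition of 13 by syringe pump to about 2 mM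
Reagents that add atoms: none
Why: Proposed new method: at 110 °C the acyl Meldrum's acid loses acetone and CO2 (the known retro-[4+2] route to acylketenes) to give 14, whose C8–H, flanked by the C7 ketone and the pyranone, enolises to the (Z)-dienylketene 15, in which C5=C6, C7=C8 and C8a=C4a form a hexatriene with the ketene carbon C5 held over C4a. A thermal disrotatory 6π-electrocyclisation (in polar terms, C-acylation of the enol-ether β-carbon C4a by the ketene) forms C4a–C5 and closes ring A as the six-membered dienone 16, and a proton shift from C4a to O5 aromatises it to 17, helped by the hydrogen bond from 5-OH to the C4 carbonyl. The closest known reactions are the dienylketene-to-phenol electrocyclisation that ends cyclobutenone benzannulations (Danheiser benzannulation, Moore cyclisation, where the third π bond may belong to a heteroarene) and the ketene ring closure of aminomethylene Meldrum's acids to 4-quinolones; no closure onto a 4-pyranone C=C bond is known. No stereocentre results, because C8 of 13 and C4a of 16 both end sp2. Regioselectivity needs no control, since C4a is the only carbon that the ketene carbon of 15 can reach through a six-membered transition state. The chemoselectivity that is needed, ring closure ahead of ketene dimerisation and of ketene capture by the phenols of 17, is secured by slow addition at high dilution, and the neutral medium at 110 °C should spare the SEM ether and the aryl prenyl ether, whose Claisen rearrangement needs a higher temperature.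

**Step 9**
Reactants: 17 5,7-dihydroxy-8-methoxy-4'-prenyloxy-3-(SEM-oxy)flavone
Product: 18 3,5,7-trihydroxy-8-methoxy-4'-prenyloxyflavone
Conditions: Bu4NF (1 M in THF, excess), H2NCH2CH2NH2, THF, 60 °C, Ar; then AcOH
Reagents that add atoms: none
Why: Fluoride-induced fragmentation of the SEM ether (attack at silicon, loss of ethylene and formaldehyde) frees the 3-OH without touching the prenyl and methyl ethers, and ethylenediamine intercepts the formaldehyde before it can hydroxymethylate C6 of the phloroglucinol-type ring A.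

**Compound list**
1 | 4-hydroxyphenylboronic acid | OB(O)c1ccc(O)cc1 | starting material
2 | prenyl bromide (1-bromo-3-methylbut-2-ene) | CC(C)=CCBr | starting material
3 | 4-(prenyloxy)phenylboronic acid | CC(C)=CCOc1ccc(B(O)O)cc1 | intermediate
4 | kojic acid | O=c1cc(CO)occ1O | starting material
5 | 2-bromo-3-hydroxy-6-(hydroxymethyl)-4H-pyran-4-one | O=c1cc(CO)oc(Br)c1O | intermediate
6 | 2-bromo-6-(hydroxymethyl)-3-(SEM-oxy)-4H-pyran-4-one | O=c1cc(CO)oc(Br)c1OCOCC[Si](C)(C)C | intermediate
7 | 2-bromo-6-(methoxymethyl)-3-(SEM-oxy)-4H-pyran-4-one | COCc1cc(=O)c(OCOCC[Si](C)(C)C)c(Br)o1 | intermediate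
8 | 6-(methoxymethyl)-2-[4-(prenyloxy)phenyl]-3-(SEM-oxy)-4H-pyran-4-one | COCc1cc(=O)c(OCOCC[Si](C)(C)C)c(-c2ccc(OCC=C(C)C)cc2)o1 | intermediate
9 | lithium 2-(methoxymethylidene)-6-[4-(prenyloxy)phenyl]-5-(SEM-oxy)-2H-pyran-4-olate (extended enolate of 8, not isolated) | [Li+].COC=C1C=C([O-])C(OCOCC[Si](C)(C)C)=C(c2ccc(OCC=C(C)C)cc2)O1 | intermediate
10 | lithium (RS)-2-methoxy-2-{4-oxo-6-[4-(prenyloxy)phenyl]-5-(SEM-oxy)-4H-pyran-2-yl}acetate (not isolated) | [Li+].COC(C(=O)[O-])c1cc(=O)c(OCOCC[Si](C)(C)C)c(-c2ccc(OCC=C(C)C)cc2)o1 | intermediate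
11 | (RS)-2-methoxy-2-{4-oxo-6-[4-(prenyloxy)phenyl]-5-(SEM-oxy)-4H-pyran-2-yl}acetic acid | COC(C(=O)O)c1cc(=O)c(OCOCC[Si](C)(C)C)c(-c2ccc(OCC=C(C)C)cc2)o1 | intermediate
12 | Meldrum's acid (2,2-dimethyl-1,3-dioxane-4,6-dione) | CC1(C)OC(=O)CC(=O)O1 | starting material
13 | (RS)-5-(1-hydroxy-2-methoxy-2-{4-oxo-6-[4-(prenyloxy)phenyl]-5-(SEM-oxy)-4H-pyran-2-yl}ethylidene)-2,2-dimethyl-1,3-dioxane-4,6-dione | CC1(C)OC(=O)C(=C(O)C(OC)c2cc(=O)c(OCOCC[Si](C)(C)C)c(-c3ccc(OCC=C(C)C)cc3)o2)C(=O)O1 | intermediate
14 | (RS)-4-methoxy-4-{4-oxo-6-[4-(prenyloxy)phenyl]-5-(SEM-oxy)-4H-pyran-2-yl}but-1-ene-1,3-dione (acylketene, not isolated) | COC(C(=O)C=C=O)c1cc(=O)c(OCOCC[Si](C)(C)C)c(-c2ccc(OCC=C(C)C)cc2)o1 | intermediate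
15 | (Z)-3-hydroxy-4-methoxy-4-{4-oxo-6-[4-(prenyloxy)phenyl]-5-(SEM-oxy)-4H-pyran-2-yl}buta-1,3-dien-1-one (dienylketene, not isolated) | CO/C(c1cc(=O)c(OCOCC[Si](C)(C)C)c(-c2ccc(OCC=C(C)C)cc2)o1)=C(\O)C=C=O | intermediate
16 | (RS)-7-hydroxy-8-methoxy-2-[4-(prenyloxy)phenyl]-3-(SEM-oxy)-4aH-chromene-4,5-dione (not isolated) | COC1=C2OC(c3ccc(OCC=C(C)C)cc3)=C(OCOCC[Si](C)(C)C)C(=O)C2C(=O)C=C1O | intermediate
17 | 5,7-dihydroxy-8-methoxy-4'-prenyloxy-3-(SEM-oxy)flavone | COc1c(O)cc(O)c2c(=O)c(OCOCC[Si](C)(C)C)c(-c3ccc(OCC=C(C)C)cc3)oc12 | intermediate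
18 | 3,5,7-trihydroxy-8-methoxy-4'-prenyloxyflavone | COc1c(O)cc(O)c2c(=O)c(O)c(-c3ccc(OCC=C(C)C)cc3)oc12 | target

**Step count and risks**
Total steps: 9. Longest linear sequence: 8 steps (kojic acid 4 to 18, steps 2 to 9).

Steps most likely to fail:

1. Step 8 (proposed new method). The ketene may be consumed by dimerisation or by addition of phenolic OH groups before the weakly nucleophilic vinylogous-ester carbon C4a closes the ring, or enolisation toward C8 may be too slow.
Fallback (known chemistry, ring A bought and ring C closed last): it sets out from prenyl bromide 2 and returns at target 18. 4-Hydroxybenzaldehyde is alkylated with 2 (K2CO3, DMF) to 4-(prenyloxy)benzaldehyde F1. 2',4',6'-Trihydroxyacetophenone is treated with two equivalents of SEMCl (i-Pr2NEt, CH2Cl2); the chelated ortho-hydroxyl should stay free, giving 1-[2-hydroxy-4,6-bis(SEM-oxy)phenyl]ethanone F2. Iodination ortho to the free hydroxyl (NIS, DMF) should give 1-[2-hydroxy-3-iodo-4,6-bis(SEM-oxy)phenyl]ethanone F3. Copper-catalysed Ullmann methoxylation (NaOMe, CuI, MeOH/DMF, 100 °C) then gives 1-[2-hydroxy-3-methoxy-4,6-bis(SEM-oxy)phenyl]ethanone F4. Claisen–Schmidt condensation of F4 with F1 (KOH, EtOH) gives (E)-2'-hydroxy-3'-methoxy-4-prenyloxy-4',6'-bis(SEM-oxy)chalcone F5. Algar–Flynn–Oyamada oxidation (H2O2, NaOH, MeOH) closes ring C through the only free hydroxyl, the one next to the methoxy group, and should give 3-hydroxy-8-methoxy-4'-prenyloxy-5,7-bis(SEM-oxy)flavone F6. Bu4NF/ethylenediamine as in step 9 removes both SEM groups and gives 18.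

2. Step 6. Carboxylation may be incomplete or reversible, and the vinylogous β-keto acid 11 may lose CO2 during acidification and isolation.
Fallback: it sets out from 8 and returns at 13 without a free acid. The dienolate 9 (from 8 with 2.2 equiv LiN(SiMe3)2, THF, −78 °C) is trapped with 1,1'-carbonyldiimidazole to give the acyl imidazole 1-(2-methoxy-2-{4-oxo-6-[4-(prenyloxy)phenyl]-5-(SEM-oxy)-4H-pyran-2-yl}acetyl)imidazole F7, present as its enolate. Meldrum's acid 12 (excess) is then added to the cold mixture; it protonates that enolate and is C-acylated by F7 on warming, the usual acyl-imidazole route to acyl Meldrum's acids, giving 13.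

3. Step 7. The activated acid may form a ketene and self-condense, or 13, which cannot be chromatographed, may lose acetone and CO2 prematurely during work-up.
Fallback: it sets out from 11 and returns at acylketene 14 inside step 8, and so at 17. Masamune-type chain extension (CDI, THF, through the acyl imidazole F7 formed in the flask; then Mg(O2CCH2CO2t-Bu)2, rt) gives tert-butyl 4-methoxy-3-oxo-4-{4-oxo-6-[4-(prenyloxy)phenyl]-5-(SEM-oxy)-4H-pyran-2-yl}butanoate F8, a β-keto ester that can be purified and stored. Heated at high dilution in toluene or xylene (110–140 °C), F8 loses tert-butanol, the known thermal route from tert-butyl β-keto esters to acylketenes, and delivers 14, which continues as in step 8.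

**Further compounds**
F1 | step 8 | 4-(prenyloxy)benzaldehyde | CC(C)=CCOc1ccc(C=O)cc1
F2 | step 8 | 1-[2-hydroxy-4,6-bis(SEM-oxy)phenyl]ethanone | CC(=O)c1c(O)cc(OCOCC[Si](C)(C)C)cc1OCOCC[Si](C)(C)C
F3 | step 8 | 1-[2-hydroxy-3-iodo-4,6-bis(SEM-oxy)phenyl]ethanone | CC(=O)c1c(O)c(I)c(OCOCC[Si](C)(C)C)cc1OCOCC[Si](C)(C)C
F4 | step 8 | 1-[2-hydroxy-3-methoxy-4,6-bis(SEM-oxy)phenyl]ethanone | CC(=O)c1c(O)c(OC)c(OCOCC[Si](C)(C)C)cc1OCOCC[Si](C)(C)C
F5 | step 8 | (E)-2'-hydroxy-3'-methoxy-4-prenyloxy-4',6'-bis(SEM-oxy)chalcone | O=C(/C=C/c1ccc(OCC=C(C)C)cc1)c1c(O)c(OC)c(OCOCC[Si](C)(C)C)cc1OCOCC[Si](C)(C)C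
F6 | step 8 | 3-hydroxy-8-methoxy-4'-prenyloxy-5,7-bis(SEM-oxy)flavone | COc1c(OCOCC[Si](C)(C)C)cc(OCOCC[Si](C)(C)C)c2c(=O)c(O)c(-c3ccc(OCC=C(C)C)cc3)oc12
F7 | step 6 | 1-(2-methoxy-2-{4-oxo-6-[4-(prenyloxy)phenyl]-5-(SEM-oxy)-4H-pyran-2-yl}acetyl)imidazole (racemic) | COC(C(=O)n1ccnc1)c1cc(=O)c(OCOCC[Si](C)(C)C)c(-c2ccc(OCC=C(C)C)cc2)o1
F8 | step 7 | tert-butyl 4-methoxy-3-oxo-4-{4-oxo-6-[4-(prenyloxy)phenyl]-5-(SEM-oxy)-4H-pyran-2-yl}butanoate (racemic) | COC(C(=O)CC(=O)OC(C)(C)C)c1cc(=O)c(OCOCC[Si](C)(C)C)c(-c2ccc(OCC=C(C)C)cc2)o1
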